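## Retrosynthetic overview

1. Chain: (2E,6E)-farnesyl bromide 1 and methallyl alcohol 2 (as its dianion 3) are the precursors of dienol 4 through one allyl–allyl SN2 bond; no ring yet.
2. Temporary ring: 4 and but-3-enoic acid 5 give ester 6, the ring-closing-metathesis precursor of dihydropyranone 7. This ring locks the CH2O group cis to the future C5–CH2. Then 7 → 8 (terminal E-allylic hydroxylation) → lactol 9.
3. Nucleophile: methyl 4-hydroxybut-2-ynoate 10 → (Z)-β-iodo enoate 11 → vinylchromium 12, a β-acyl vinyl anion (homoenolate-type d3 reagent).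
4. Key disconnection: the butenolide C4–C5 bond, between the acrylate β-carbon of 12 and the aldehyde carbon of 13 (open form of 9). Both carbons are electrophilic in their parent functions. Ligand control sets C5 (R), and alkoxide 14 lactonises to Hippolide F 15.
5. Ring order: the dihydropyranone is formed first and opened in the key step; the butenolide, the only ring of the target, is formed last.

Assumption: the (S)-sulfonamide ligand, (S)-N-[2-(4-isopropyl-4,5-dihydrooxazol-2-yl)-6-methylphenyl]methanesulfonamide, is taken to direct Si-face attack by analogy with reported aldehyde couplings; if the first run gave 5S, its mirror image would be used.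

## Route

Step 1
Reactants: 1 (2E,6E)-farnesyl bromide; 2 2-methylprop-2-en-1-ol
Product: 4 (5E,9E)-6,10,14-trimethyl-2-methylidenepentadeca-5,9,13-trien-1-ol, via dilithiated 2-methylprop-2-en-1-ol 3 (not isolated)
Conditions: 2 (2 equiv), n-BuLi (4 equiv), TMEDA, Et2O, 0 °C → rt; then 1, THF, −78 °C → rt; H2O
Reagents that add atoms: none
Why: Dianion alkylation: the alkoxide-directed allylic lithiation gives a 2-(oxidomethyl)allyl anion with two equivalent CH2 termini, which C-alkylates the primary allylic bromide by SN2 with the E olefins untouched.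

Step 2
Reactants: 4; 5 but-3-enoic acid
Product: 6 (5E,9E)-6,10,14-trimethyl-2-methylidenepentadeca-5,9,13-trien-1-yl but-3-enoate
Conditions: DCC, DMAP (5 mol %), CH2Cl2, 0 °C
Reagents that add atoms: none
Why: Steglich esterification of a primary allylic alcohol; low temperature and little DMAP keep the but-3-enoate from isomerising to the crotonate.

Step 3
Reactants: 6
Product: 7 5-[(3E,7E)-4,8,12-trimethyltrideca-3,7,11-trien-1-yl]-3,6-dihydro-2H-pyran-2-one
Conditions: second-generation Grubbs catalyst (H2IMes)(PCy3)Cl2Ru=CHPh (5 mol %), 1,4-benzoquinone (10 mol %), CH2Cl2 (0.005 M), 40 °C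
Reagents that add atoms: none
Why: Ring-closing metathesis starts at the terminal vinyl group and closes the six-membered ring onto the 1,1-disubstituted olefin far faster than it touches the chain trisubstituted olefins; the ring forces CH2O and CH2C(=O) cis on the new olefin.

Step 4
Reactants: 7
Product: 8 5-[(3E,7E,11E)-13-hydroxy-4,8,12-trimethyltrideca-3,7,11-trien-1-yl]-3,6-dihydro-2H-pyran-2-one
Conditions: SeO2 (0.3 equiv), t-BuOOH (3 equiv), salicylic acid (0.1 equiv), CH2Cl2, 0 °C → rt; stopped at partial conversion, 7 recycled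
Reagents that add atoms: selenium dioxide, O=[Se]=O (catalytic oxygen carrier); tert-butyl hydroperoxide, CC(C)(C)OO (terminal oxygen source)
Why: Catalytic Riley allylic oxidation (ene reaction then 2,3-sigmatropic shift) prefers the most electron-rich, least hindered terminal isopropylidene and gives the E-CH2OH, as with farnesyl and geranylgeranyl acetates; the ring olefin is deactivated by its allylic acyloxy group.

Step 5
Reactants: 8
Product: 9 5-[(3E,7E,11E)-13-hydroxy-4,8,12-trimethyltrideca-3,7,11-trien-1-yl]-3,6-dihydro-2H-pyran-2-ol (anomer mixture)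
Conditions: i-Bu2AlH (2.3 equiv), CH2Cl2, −78 °C; aq. KNaC4H4O6
Reagents that add atoms: none
Why: Partial lactone reduction stops at the hemiacetal stage at −78 °C (the first equivalent only deprotonates the hydroxyl); the lactol is a stable, storable form of the isomerisation-prone β,γ-unsaturated aldehyde.

Step 6
Reactants: 10 methyl 4-hydroxybut-2-ynoate
Product: 11 methyl (Z)-4-hydroxy-3-iodobut-2-enoate
Conditions: LiI (1.3 equiv), AcOH (1.3 equiv), MeCN, 70 °C
Reagents that add atoms: lithium iodide, [Li+].[I-]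
Why: Hydroiodination of an ynoate: iodide adds to the β-carbon and the proton is delivered anti, so iodine ends cis to the ester (Z) and the CH2OH trans to it, where it cannot lactonise.

Step 7
Reactants: 9; 11
Product: 15 Hippolide F, via vinylchromium reagent 12 (not isolated), via open-chain hydroxy aldehyde 13 (not isolated), via chromium alkoxide of hydroxy enoate 14 (not isolated)
Conditions: CrCl2 (5 equiv), (S)-sulfonamide ligand (5.5 equiv), Et3N (5.5 equiv), THF, rt; then NiCl2 (2 mol %), 11 (2 equiv), 9, rt, 36 h; aq. ethylenediamine; SiO2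
Reagents that add atoms: none
Why: Proposed new method: zerovalent nickel (from NiCl2 and divalent chromium) inserts into the C–I bond of 11 and hands the vinyl group to trivalent chromium with retention, giving the weakly basic β-(methoxycarbonyl)vinylchromium 12, which survives the free hydroxyls and adds to the small equilibrium amount of aldehyde 13 released from lactol 9; the chiral sulfonamide on chromium directs attack to the Si face (5R), and the alkoxide 14, cis to the ester, lactonises with loss of methanol; the closest known chemistry is the Nozaki–Hiyama–Kishi butenolide annulation of (Z)-β-iodoacrylates with aldehydes and Kishi's sulfonamide-ligand asymmetric Ni/Cr coupling, here extended to an unprotected lactol.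

## Compound list

1 | (2E,6E)-farnesyl bromide, (2E,6E)-1-bromo-3,7,11-trimethyldodeca-2,6,10-triene | CC(C)=CCC/C(C)=C/CC/C(C)=C/CBr | starting material
2 | 2-methylprop-2-en-1-ol (methallyl alcohol) | CC(=C)CO | starting material
3 | dilithiated 2-methylprop-2-en-1-ol | [Li+].[Li+].[CH2-]C(=C)C[O-] | intermediate (not isolated)
4 | (5E,9E)-6,10,14-trimethyl-2-methylidenepentadeca-5,9,13-trien-1-ol | CC(C)=CCC/C(C)=C/CC/C(C)=C/CCC(=C)CO | intermediate
5 | but-3-enoic acid | C=CCC(=O)O | starting material
6 | (5E,9E)-6,10,14-trimethyl-2-methylidenepentadeca-5,9,13-trien-1-yl but-3-enoate | CC(C)=CCC/C(C)=C/CC/C(C)=C/CCC(=C)COC(=O)CC=C | intermediate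
7 | 5-[(3E,7E)-4,8,12-trimethyltrideca-3,7,11-trien-1-yl]-3,6-dihydro-2H-pyran-2-one | CC(C)=CCC/C(C)=C/CC/C(C)=C/CCC1=CCC(=O)OC1 | intermediate
8 | 5-[(3E,7E,11E)-13-hydroxy-4,8,12-trimethyltrideca-3,7,11-trien-1-yl]-3,6-dihydro-2H-pyran-2-one | C/C(=C\CC/C(C)=C/CC/C(C)=C/CCC1=CCC(=O)OC1)CO | intermediate
9 | 5-[(3E,7E,11E)-13-hydroxy-4,8,12-trimethyltrideca-3,7,11-trien-1-yl]-3,6-dihydro-2H-pyran-2-ol (anomer mixture) | C/C(=C\CC/C(C)=C/CC/C(C)=C/CCC1=CCC(O)OC1)CO | intermediate
10 | methyl 4-hydroxybut-2-ynoate | COC(=O)C#CCO | starting material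
11 | methyl (Z)-4-hydroxy-3-iodobut-2-enoate | COC(=O)/C=C(\I)CO | intermediate
12 | [(Z)-1-hydroxy-4-methoxy-4-oxobut-2-en-2-yl]chromium dichloride (trivalent chromium; drawn without the sulfonamide ligand it carries in the flask) | COC(=O)/C=C(\[Cr](Cl)Cl)CO | intermediate (not isolated)
13 | (3Z,7E,11E,15E)-17-hydroxy-4-(hydroxymethyl)-8,12,16-trimethylheptadeca-3,7,11,15-tetraenal | C/C(=C\CC/C(C)=C/CC/C(C)=C/CC/C(=C/CC=O)CO)CO | intermediate (not isolated)
14 | methyl (2Z,4R,6Z,10E,14E,18E)-4,20-dihydroxy-3,7-bis(hydroxymethyl)-11,15,19-trimethylicosa-2,6,10,14,18-pentaenoate (present as its chromium alkoxide) | C/C(=C\CC/C(C)=C/CC/C(C)=C/CC/C(=C/C[C@@H](O)/C(CO)=C\C(=O)OC)CO)CO | intermediate (not isolated)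
15 | Hippolide F, (5R)-5-[(2Z,6E,10E,14E)-16-hydroxy-3-(hydroxymethyl)-7,11,15-trimethylhexadeca-2,6,10,14-tetraen-1-yl]-4-(hydroxymethyl)furan-2(5H)-one | C/C(=C\CC/C(C)=C/CC/C(C)=C/CC/C(=C/C[C@H]1OC(=O)C=C1CO)CO)CO | target

## Step count and risks

Total steps: 7. Longest linear sequence: 6 (steps 1, 2, 3, 4, 5 and 7); step 6 is a one-step side branch. No protecting groups are used.

**Risk A, step 7 (highest).** The lactol may release too little aldehyde, the three free hydroxyls may slow the chromium reagent, and the cis CH2OH of 13 may chelate chromium and erode the enantioselectivity. The fallback sets out from 9 and comes back at 15. It builds the butenolide in two bond-forming events and sets the stereocentre by a catalytic zinc alkynylation instead. Lactol 9, which opens readily as its zinc alkoxide, is treated with methyl propiolate, Me2Zn and the ProPhenol enantiomer that gives the 4R carbinol (toluene, 4 °C) to give the (4R)-4-hydroxy-2-ynoate F1. Excess (i-PrO)Me2SiCH2MgCl with CuI (THF, −78 → −30 °C) then adds syn across the ynoate, which puts the carbinol cis to the ester and closes the ring to the 4-(silylmethyl)butenolide F2. Tamao oxidation (H2O2, KF, KHCO3, THF/MeOH) converts C–Si into C–OH and gives 15.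

**Risk B, step 4.** The oxidation must pick one of four trisubstituted olefins and spare the activated ring CH2; low conversion or mixtures are possible. The fallback sets out from dianion 3 together with a new commercial starting material, (2E,6E)-farnesyl acetate F3, used in place of 1, and comes back at 8. It moves the oxidation to the best-precedented substrate. SeO2/t-BuOOH on F3 gives the 12-hydroxy acetate F4; TBSCl/imidazole gives the silyl ether acetate F5; K2CO3/MeOH gives the allylic alcohol F6; CBr4/PPh3 gives the silyloxy bromide F7. Alkylation of F7 with 3 gives the silyloxy dienol F8, DCC and 5 give the silyloxy but-3-enoate F9, ring-closing metathesis gives the silyl-protected lactone F10, and HF·pyridine in THF gives 8.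

**Risk C, step 3.** Ruthenium hydride can isomerise the but-3-enoate to the crotonate, which then closes to a ring-contracted butenolide; the chain olefins may also interfere. The fallback sets out from 4 and comes back at 7, and replaces metathesis by a palladium carbonylative lactonisation. Hydroxyl-directed epoxidation of 4 (VO(acac)2, t-BuOOH) gives the epoxy alcohol F11. Excess dimethylsulfonium methylide (trimethylsulfonium iodide, n-BuLi, THF) opens the epoxide at its CH2 and eliminates dimethyl sulfide to give the vinyl diol F12. Carbonyldiimidazole closes the vinyl cyclic carbonate F13. With Pd(PPh3)4 under CO (20 bar, THF, 60 °C), zerovalent palladium ionises the carbonate, CO2 is lost, CO inserts at the unsubstituted allyl terminus, and the tethered alkoxide captures the acyl-palladium. It can only reach the acyl group from the Z-configured allyl, so the product is 7. The closest precedent is Tsuji's decarboxylative carbonylation of allylic carbonates to β,γ-unsaturated esters.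

## Further compounds

F1 | step 7 | methyl (4R,6Z,10E,14E,18E)-4,20-dihydroxy-7-(hydroxymethyl)-11,15,19-trimethylicosa-6,10,14,18-tetraen-2-ynoate | C/C(=C\CC/C(C)=C/CC/C(C)=C/CC/C(=C/C[C@@H](O)C#CC(=O)OC)CO)CO
F2 | step 7 | (5R)-5-[(2Z,6E,10E,14E)-16-hydroxy-3-(hydroxymethyl)-7,11,15-trimethylhexadeca-2,6,10,14-tetraen-1-yl]-4-{[dimethyl(propan-2-yloxy)silyl]methyl}furan-2(5H)-one | C/C(=C\CC/C(C)=C/CC/C(C)=C/CC/C(=C/C[C@H]1OC(=O)C=C1C[Si](C)(C)OC(C)C)CO)CO
F3 | step 4 | (2E,6E)-3,7,11-trimethyldodeca-2,6,10-trien-1-yl acetate (farnesyl acetate, new commercial starting material) | CC(C)=CCC/C(C)=C/CC/C(C)=C/COC(C)=O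
F4 | step 4 | (2E,6E,10E)-12-hydroxy-3,7,11-trimethyldodeca-2,6,10-trien-1-yl acetate | C/C(=C\CC/C(C)=C/CC/C(C)=C/COC(C)=O)CO
F5 | step 4 | (2E,6E,10E)-12-[(tert-butyldimethylsilyl)oxy]-3,7,11-trimethyldodeca-2,6,10-trien-1-yl acetate | C/C(=C\CC/C(C)=C/CC/C(C)=C/COC(C)=O)CO[Si](C)(C)C(C)(C)C
F6 | step 4 | (2E,6E,10E)-12-[(tert-butyldimethylsilyl)oxy]-3,7,11-trimethyldodeca-2,6,10-trien-1-ol | C/C(=C\CC/C(C)=C/CC/C(C)=C/CO)CO[Si](C)(C)C(C)(C)C
F7 | step 4 | tert-butyl{[(2E,6E,10E)-12-bromo-2,6,10-trimethyldodeca-2,6,10-trien-1-yl]oxy}dimethylsilane | C/C(=C\CC/C(C)=C/CC/C(C)=C/CBr)CO[Si](C)(C)C(C)(C)C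
F8 | step 4 | (5E,9E,13E)-15-[(tert-butyldimethylsilyl)oxy]-6,10,14-trimethyl-2-methylidenepentadeca-5,9,13-trien-1-ol | C/C(=C\CC/C(C)=C/CC/C(C)=C/CCC(=C)CO)CO[Si](C)(C)C(C)(C)C
F9 | step 4 | (5E,9E,13E)-15-[(tert-butyldimethylsilyl)oxy]-6,10,14-trimethyl-2-methylidenepentadeca-5,9,13-trien-1-yl but-3-enoate | C/C(=C\CC/C(C)=C/CC/C(C)=C/CCC(=C)COC(=O)CC=C)CO[Si](C)(C)C(C)(C)C
F10 | step 4 | 5-[(3E,7E,11E)-13-[(tert-butyldimethylsilyl)oxy]-4,8,12-trimethyltrideca-3,7,11-trien-1-yl]-3,6-dihydro-2H-pyran-2-one | C/C(=C\CC/C(C)=C/CC/C(C)=C/CCC1=CCC(=O)OC1)CO[Si](C)(C)C(C)(C)C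
F11 | step 3 | {2-[(3E,7E)-4,8,12-trimethyltrideca-3,7,11-trien-1-yl]oxiran-2-yl}methanol (racemic) | CC(C)=CCC/C(C)=C/CC/C(C)=C/CCC1(CO)CO1
F12 | step 3 | 2-[(3E,7E)-4,8,12-trimethyltrideca-3,7,11-trien-1-yl]but-3-ene-1,2-diol (racemic) | CC(C)=CCC/C(C)=C/CC/C(C)=C/CCC(O)(CO)C=C
F13 | step 3 | 4-ethenyl-4-[(3E,7E)-4,8,12-trimethyltrideca-3,7,11-trien-1-yl]-1,3-dioxolan-2-one (racemic) | CC(C)=CCC/C(C)=C/CC/C(C)=C/CCC1(C=C)COC(=O)O1
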